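## The problem

Target 32 is a stilbene trimer in which two 2,3-trans-2,3-diaryl-2,3-dihydrobenzofurans are joined head to tail. C3 of dihydrobenzofuran 1 (O1, C2, C3, C3a, C4–C7, C7a; its benzo ring is ring A) is bonded to C6' of the benzo ring (the hub) of dihydrobenzofuran 2 (primed atoms). Ring A also carries the 4-OH and the 6-(E)-4-hydroxystyryl group (ring C). C2 bears a 4-hydroxyphenyl ring (ring B), C2' a 2,4-dihydroxyphenyl ring (ring D) and C3' a 3,5-dihydroxyphenyl ring (ring E).

There are four stereocentres, all S, in two trans pairs. Within a pair the C3-type centre can dictate the C2-type centre, because each C2–O bond is a benzylic aryl ether that can open and re-close to the more stable trans ring. The two pairs are separated by the flat hub and cannot control each other, so absolute control is needed twice, at C3' and at C3. Both of these carbons are diarylmethines attached to an arene carbon flanked by two oxygenated positions (C3a', C3a), so every C–C bond to them is crowded.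

The molecule will not survive boron-halide ether cleavage (it ionises C2–O1 and C2'–O1', the latter activated by the ortho and para oxygens of ring D), hydrogenolysis or hydrogenation (benzylic ethers, stilbene), or one-electron oxidants (eight phenols, a resveratrol-like stilbene).

The feature that allows a short end game is C2: it carries O1 and a para-hydroxyphenyl ring. O1–C2 is therefore the formal 1,6-adduct of a para-quinone methide, derived from the ArCH2 group of a 4-alkylphenol, with one of the two equivalent ring A hydroxyls that flank C3a.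

## Retrosynthesis

**O1–C2.** The last bond formed is O1–C2 of 32, cut to para-quinone methide 31 and, one oxidation level below, seco-phenol 30. Cutting here rather than at C2–C3 or C3–C3a keeps every carbon–carbon bond in place before the end. A closure from a C2 carbinol would instead need an extra oxygen carried through the route and acid in the last step. 30 is simpler by one ring and one stereocentre, and C2 will follow from C3. The forward reaction must dehydrogenate one ArCH2 group among nine phenols. That is asked of a flavin-dependent 4-alkylphenol oxidase, because a chemical hydride acceptor would prefer the more electron-rich C2'–H.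

**Oxygen protection.** 30 is taken back to 29, in which the seven hydroxyls outside ring A are silyl ethers (TIPS on ring system 2, TBS on rings B and C) and the two ring A hydroxyls are free. Only Si–O bonds are cut, with fluoride. Methyl or benzyl ethers would be quicker to install, but their removal would ionise or cleave C2'–O1' and endanger the stilbene. Most of the extra steps of the route are spent on this choice.

**C3–H.** 29 is cut at C3–H to triarylethylene 28, and 28 to tertiary carbinol 27 (water across C2=C3, two MOM ethers restored). The hydrogen is delivered as hydride to the ortho-quinone methide that 28 forms through its ring A hydroxyls under a chiral phosphoric acid. Metal-catalysed asymmetric hydrogenation of a triarylethylene was weighed for the same bond and set aside. It needs a single alkene isomer, and the ring A aryl group, twisted out of plane by its two ortho oxygens, shields both alkene faces from a metal. The quinone-methide route erases alkene geometry, uses the very hydroxyls that cause the crowding, and needs a reagent no larger than hydride.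

**C2–C3 and C3–C6'.** 27 is cut at C2–C3 into ketone 22 and benzylmagnesium chloride 26 (from chloride 25, alcohol 24, aldehyde 23). 22 is cut through carbinol 21 at C3–C6' into aryllithium 20, made from bromide 16, and aldehyde 19. Making the bond to the hub on an aldehyde and the benzyl bond on the non-enolisable ketone is the safer order; the reverse needs an aryl nucleophile to add to an enolisable ketone. The cut is convergent: 16 holds both stereocentres of ring system 2, and 19 holds ring A and the stilbene.

**Ring A fragment.** 19 is cut at the aryl–vinyl bond into bromide 17 and styrene 18, and 17 goes back through diol 2 to commercial 1. The bromide is para to the formyl group, which suits an arylation of the alkene. Installing the stilbene here keeps palladium away from the late intermediates.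

**Ring system 2, C2'–C3'.** 16 is related to its cis isomer 15 (C2' only), and 15 is cut at C2'–C3' to diazo compound 14 and hydrazone 13. A diaryl carbene at C3' inserts into the benzylic C–H bond of the ortho benzyl ether. This was preferred to closing O1'–C2' by a second quinone-methide reaction, because the 2,4-dioxygenated benzyl nucleophile that would need is not a practical reagent, whereas here the same unit enters as stable benzyl alcohol 5. The forward step sets C3' under catalyst control; C2' is then corrected to trans by reversible opening of the benzylic ether.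

**The carbene precursor.** 13 comes from hydrazone 12 by silylation, 12 from ketone 11, 11 from carbinol 10, and 10 from aryllithium 9 (from bromide 8 and diol 7) and aldehyde 6. 6 is the mono-ether of 2 with 5, which comes from 3 through 4. The ortho hydroxyl is left free until 12 is formed, because a ketone with two ortho substituents condenses with hydrazine far more readily when one of them is a hydrogen-bonding OH. It is then capped with a silyl group that offers the carbene no competing C–H bond.

## Roads not taken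

**Alternative 1:** ring A is built around C3a instead of being bought.
- Cut: three ring bonds (C3a–C4, C4–C5, C7–C7a).
- Forward key step: cyclobutenone A2 is heated with siloxyalkyne A3, which already carries C3 and an oxygenated C2. A2 ring-opens and adds across the alkyne; a second four-electron opening, six-electron closure and tautomerisation would give phenol A1 (Danheiser benzannulation).
- Merits: the crowded bond between C3 and the doubly ortho-oxygenated carbon is never made by a coupling, because the arene grows from the alkyne carbon that C3 sits on. C3 and C2 are set earlier on an open chain, where control is routine. The ring A oxygens emerge differentiated (OH, OTIPS) with the styryl arm in place, and closure of ring 1 from the C2 silyl ether is plain acid chemistry.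
- Weak points: the aryl group on C3 of A1 is only a 3,5-dimethoxyphenyl ring, so ring system 2 with its two stereocentres would still have to be built on it, between two methoxy groups and late. Carrying complete ring system 2 through the synthesis of A3 instead puts a propargylic, doubly benzylic stereocentre next to an ynol ether for several steps. The thermal step must tolerate a styryl group with other pericyclic options. The methyl ethers bring back Lewis-acid demethylation in the presence of ring system 2.
- Comparison: for C3 and for closing ring 1 this road uses better-known chemistry than the chosen plan, whose last step has no direct precedent. The chosen plan sets against it that ring system 2 arrives as one finished, enantiopure block (16), that ring 1 is closed last on the unprotected phenol with O2 as the only reagent, and that no sensitive alkyne has to be assembled.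

**Alternative 2:** ring system 2 by a formal [4+1] annulation.
- Cut: C2'–C3' and O1'–C2' together.
- Forward key step: Cs2CO3 expels sulfinate from sulfone A5 and deprotonates chiral sulfonium salt A6 (the enantiomer that gives the 2S,3S ring) in one flask. The carbon of A6 bonds to the benzylic carbon of A5, and the phenoxide then displaces the thiolane, giving A4, the pentamethyl analogue of 16.
- Merits: one step forms two bonds, the ring and both stereocentres, trans by mechanism. A5 is about three steps from 1 and an aryllithium. The way to a 6-bromide of ring system 2 would be roughly half as long as steps 2 to 10 here, and A4 is the kind of block that step 13 needs. In step count this road is better than what was chosen for ring system 2.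
- Weak points: enantiocontrol rests on a stoichiometric chiral sulfide and a semi-stabilised benzyl ylide, a pairing much less proven in such annulations than acyl-stabilised ylides. The methyl ethers of A4 cannot be removed later without Lewis acids that ionise C2'–O1'. As a plan for the whole molecule it leaves C3, C2 and ring 1 to a second, purely reagent-controlled annulation on ring A.
- Comparison: against the shorter access the chosen plan sets a ring-forming step (step 10) of a type established for 2-benzyloxy diaryl carbenes giving 2,3-diaryl-dihydrobenzofurans, silyl ethers that leave with fluoride, and a separate, reagent-free way of making ring 1.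

**Alternative 3:** ring system 1 by contraction of a flavanone.
- Cut: C3–C3a.
- Forward key step: protected naringenin A8, with the correct 2S centre from the chiral pool, is treated with PhI(OAc)2 and H2SO4 in trimethyl orthoformate. Trivalent iodine is attached at C3, the ring A carbon migrates from C4 to C3 as iodobenzene leaves, and the old C4 ends as the methyl ester of A7.
- Merits: C2 is bought; the trans relationship follows from the migration; two to three steps from a cheap natural product; a known reaction type.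
- Weak points: C3 of A7 carries CO2Me where the target carries the hub, so a whole oxygenated arene plus ring system 2 would have to be grown from, or coupled in place of, a carboxyl carbon at a crowded secondary centre. C2 of a flavanone racemises through the chalcone under acid, and 2,3-aryl migration to the isoflavone competes. The 6-oxygen must be exchanged for the styryl carbon through a triflate.
- Comparison: A7 reaches a trans-2-aryl-dihydrobenzofuran with the right C2 in far fewer steps than the chosen plan needs to reach 30, with no new method. The chosen plan sets against it that the C3 substituent, the hardest part of the target, is present from the moment C3 is created; Alternative 3 leaves that problem untouched.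

Key step: step 21

Assumption: compounds 1, 3, 7, 18 and 23 are commercial. The sense of induction of Rh2(S-PTAD)4 (step 10) is assumed as drawn, the mirror-image catalyst being used otherwise. The enantiomer of TRIP that gives 29 is used in step 19. The oxidase of step 21 is a variant still to be found by screening and mutagenesis.

Abbreviations: TIPS = triisopropylsilyl; TBS = tert-butyldimethylsilyl; MOM = methoxymethyl. RS2 = the (2S,3S)-2-[2,4-bis(TIPS-oxy)phenyl]-3-[3,5-bis(TIPS-oxy)phenyl]-4-(TIPS-oxy)-2,3-dihydro-1-benzofuran-6-yl group.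

## Route

Step 1
Reactants: 1 4-bromo-2,6-dimethoxybenzaldehyde
Product: 2 4-bromo-2,6-dihydroxybenzaldehyde
Conditions: BBr3 (3 equiv), CH2Cl2, −78 °C to rt; H2O
Reagents that add atoms: none
Why: Boron tribromide demethylation of aryl methyl ethers; both methoxy groups are ortho to the formyl group and are cleaved with chelation assistance, and nothing acid-sensitive is present yet.

Step 2
Reactants: 3 2,4-dihydroxybenzaldehyde
Product: 4 2,4-bis(TIPS-oxy)benzaldehyde
Conditions: TIPSCl (2.5 equiv), imidazole, DMAP (cat.), DMF, 50 °C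
Reagents that add atoms: chlorotriisopropylsilane, CC(C)[Si](Cl)(C(C)C)C(C)C
Why: Silylation of both phenols; warming and DMAP are used because the 2-OH is hydrogen-bonded to the aldehyde.

Step 3
Reactants: 4 2,4-bis(TIPS-oxy)benzaldehyde
Product: 5 [2,4-bis(TIPS-oxy)phenyl]methanol
Conditions: NaBH4, MeOH/THF, 0 °C
Reagents that add atoms: none
Why: Borohydride reduction of an aryl aldehyde; the bulky TIPS group resists migration from the ortho oxygen to the new benzylic oxygen under these mild conditions.

Step 4
Reactants: 2 4-bromo-2,6-dihydroxybenzaldehyde (1.3 equiv); 5 [2,4-bis(TIPS-oxy)phenyl]methanol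
Product: 6 4-bromo-2-hydroxy-6-{[2,4-bis(TIPS-oxy)phenyl]methoxy}benzaldehyde
Conditions: PPh3, DIAD, THF, 0 °C to rt
Reagents that add atoms: none
Why: Mitsunobu etherification of an acidic ortho-formyl phenol; after the first alkylation the remaining hydroxyl is locked in a hydrogen bond to the aldehyde, which holds the reaction at the mono-ether, and the neutral conditions avoid silyl migration in 5.

Step 5
Reactants: 7 5-bromobenzene-1,3-diol
Product: 8 1-bromo-3,5-bis(TIPS-oxy)benzene
Conditions: TIPSCl, imidazole, DMF, rt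
Reagents that add atoms: chlorotriisopropylsilane, CC(C)[Si](Cl)(C(C)C)C(C)C
Why: Standard silylation of two unhindered phenols.

Step 6
Reactants: 8 1-bromo-3,5-bis(TIPS-oxy)benzene (2.4 equiv); 6 4-bromo-2-hydroxy-6-{[2,4-bis(TIPS-oxy)phenyl]methoxy}benzaldehyde
Product: 10 (4-bromo-2-hydroxy-6-{[2,4-bis(TIPS-oxy)phenyl]methoxy}phenyl)[3,5-bis(TIPS-oxy)phenyl]methanol (racemic), via aryllithium 9 (not isolated)
Conditions: n-BuLi (2.3 equiv), THF, −78 °C; then 6, −78 °C; H2O
Reagents that add atoms: none
Why: Bromine–lithium exchange followed by 1,2-addition of the aryllithium; the first equivalent of 9 deprotonates the phenol of 6 and the second adds to the aldehyde, while the bromide of 6 survives because aryl–aryl exchange is slow at −78 °C.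

Step 7
Reactants: 10 the diaryl carbinol of step 6
Product: 11 (4-bromo-2-hydroxy-6-{[2,4-bis(TIPS-oxy)phenyl]methoxy}phenyl)[3,5-bis(TIPS-oxy)phenyl]methanone
Conditions: MnO2 (activated, excess), CH2Cl2, rt
Reagents that add atoms: none
Why: Activated MnO2 oxidises the doubly benzylic alcohol selectively and leaves the free phenol and the silyl ethers alone; the neutral medium avoids ionising the ortho-hydroxybenzylic alcohol.

Step 8
Reactants: 11 the ortho-hydroxy diaryl ketone of step 7
Product: 12 hydrazone of 11 (C=N isomer mixture)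
Conditions: N2H4·H2O (10 equiv), AcOH (cat.), EtOH, 80 °C
Reagents that add atoms: hydrazine, NN
Why: Hydrazone formation; the ortho hydroxyl activates the carbonyl by hydrogen bonding, which lets a ketone with two ortho substituents condense, and aryl TIPS ethers should withstand hydrazine where TBS ethers might not.

Step 9
Reactants: 12 hydrazone of 11
Product: 13 [4-bromo-2-(TIPS-oxy)-6-{[2,4-bis(TIPS-oxy)phenyl]methoxy}phenyl][3,5-bis(TIPS-oxy)phenyl]methanone hydrazone
Conditions: NaH (1.05 equiv), THF, 0 °C; TIPSCl, 0 °C to rt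
Reagents that add atoms: chlorotriisopropylsilane, CC(C)[Si](Cl)(C(C)C)C(C)C
Why: One equivalent of base deprotonates only the phenol (far more acidic than the hydrazone NH2), which is silylated on oxygen; the silyl ether gives the later carbene no nearby C–H bond, unlike an alkyl or acetal group.

Step 10
Reactants: 13 the O-silylated hydrazone of step 9
Product: 16 (2S,3S)-6-bromo-2-[2,4-bis(TIPS-oxy)phenyl]-3-[3,5-bis(TIPS-oxy)phenyl]-4-(TIPS-oxy)-2,3-dihydro-1-benzofuran (trans; the bromide RS2–Br), via diazo compound 14 (not isolated), via cis-dihydrobenzofuran 15 (not isolated)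
Conditions: MnO2, CH2Cl2, rt, filter; Rh2(S-PTAD)4 (dirhodium tetrakis[(S)-(1-adamantyl)(N-phthalimido)acetate], 1 mol %), CH2Cl2, 0 °C; then TFA (5 equiv), 0 °C to rt
Reagents that add atoms: none
Why: MnO2 dehydrogenates the hydrazone to the diaryldiazomethane, and the chiral dirhodium carboxylate converts it into a donor/donor carbene that inserts into the benzylic ether C–H bond (intramolecular 1,5 C–H insertion), forming C2'–C3' and setting C3' under catalyst control with the cis ring as kinetic product. TFA then ionises C2'–O1', which is benzylic to the ortho,para-disilyloxy ring, and re-closure gives the more stable trans ring without touching C3'.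

Step 11
Reactants: 2 4-bromo-2,6-dihydroxybenzaldehyde
Product: 17 4-bromo-2,6-bis(methoxymethoxy)benzaldehyde
Conditions: MOMCl (3 equiv), i-Pr2NEt, CH2Cl2, 0 to 40 °C
Reagents that add atoms: chloromethyl methyl ether, COCCl
Why: Acetal protection of both phenols; MOM is small enough to leave the carbonyl carbon accessible later and chelates magnesium in step 17.

Step 12
Reactants: 17 4-bromo-2,6-bis(methoxymethoxy)benzaldehyde; 18 tert-butyldimethyl(4-vinylphenoxy)silane
Product: 19 4-[(E)-2-{4-[(TBS)oxy]phenyl}ethenyl]-2,6-bis(methoxymethoxy)benzaldehyde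
Conditions: Pd(OAc)2 (5 mol %), P(o-tol)3 (10 mol %), Et3N, DMF, 90 °C
Reagents that add atoms: none
Why: Heck reaction; the bromide is para to the formyl group and adds readily to zerovalent palladium, and syn insertion followed by syn β-hydride elimination gives the E-stilbene.

Step 13
Reactants: 16 the bromide RS2–Br; 19 the stilbene aldehyde of step 12
Product: 21 {4-[(E)-2-{4-[(TBS)oxy]phenyl}ethenyl]-2,6-bis(methoxymethoxy)phenyl}(RS2)methanol (both carbinol epimers), via aryllithium 20 (not isolated)
Conditions: t-BuLi (2.1 equiv), THF, −78 °C; then 19, −78 °C; H2O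
Reagents that add atoms: none
Why: Bromine–lithium exchange at C6' (the silyloxy groups are meta to lithium, so no silyl shift is possible) and 1,2-addition to the aldehyde form C3–C6'; the carbinol configuration is irrelevant because it is oxidised next.

Step 14
Reactants: 21 the diaryl carbinol of step 13
Product: 22 {4-[(E)-2-{4-[(TBS)oxy]phenyl}ethenyl]-2,6-bis(methoxymethoxy)phenyl}(RS2)methanone
Conditions: Dess–Martin periodinane, pyridine, CH2Cl2, 0 °C to rt
Reagents that add atoms: none
Why: Dess–Martin oxidation of a doubly benzylic alcohol; the buffered, non-acidic conditions spare the stilbene, the acetals and the benzylic ether of ring system 2.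

Step 15
Reactants: 23 4-[(TBS)oxy]benzaldehyde
Product: 24 {4-[(TBS)oxy]phenyl}methanol
Conditions: NaBH4, MeOH, 0 °C
Reagents that add atoms: none
Why: Borohydride reduction of an aryl aldehyde; brief exposure at 0 °C leaves the aryl silyl ether intact.

Step 16
Reactants: 24 {4-[(TBS)oxy]phenyl}methanol
Product: 25 tert-butyl[4-(chloromethyl)phenoxy]dimethylsilane
Conditions: PPh3, N-chlorosuccinimide, CH2Cl2, 0 °C to rt
Reagents that add atoms: N-chlorosuccinimide, O=C1CCC(=O)N1Cl
Why: Appel-type chlorination under neutral conditions, so no HCl is present to cleave the silyl ether; the chloride is used at once.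

Step 17
Reactants: 25 tert-butyl[4-(chloromethyl)phenoxy]dimethylsilane (3 equiv); 22 the diaryl ketone of step 14
Product: 27 1-{4-[(E)-2-{4-[(TBS)oxy]phenyl}ethenyl]-2,6-bis(methoxymethoxy)phenyl}-1-(RS2)-2-{4-[(TBS)oxy]phenyl}ethan-1-ol (both carbinol epimers), via benzylmagnesium chloride 26 (not isolated)
Conditions: Mg turnings (I2 crystal), Et2O, 0 °C; then 22, THF, 0 °C to rt; aq NH4Cl
Reagents that add atoms: none
Why: Grignard addition to a non-enolisable diaryl ketone forms C2–C3; the ortho MOM oxygens chelate magnesium and guide the compact benzyl nucleophile to the carbonyl, and both carbinol epimers converge in step 19.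

Step 18
Reactants: 27 the tertiary carbinol of step 17
Product: 28 2-{1-(RS2)-2-{4-[(TBS)oxy]phenyl}ethenyl}-5-[(E)-2-{4-[(TBS)oxy]phenyl}ethenyl]benzene-1,3-diol (E/Z mixture at the new triaryl alkene)
Conditions: HCl (1.25 M in MeOH, 5 equiv), THF/MeOH 1:1, 0 °C to rt
Reagents that add atoms: none
Why: Acid ionises the tertiary, doubly benzylic alcohol; the cation is stabilised by both ortho oxygens, so each MOM group is lost to methanol much more easily than an ordinary aryl MOM ether (acetal cleavage assisted by ortho-quinone methide formation), and loss of a C2 proton gives the alkene. Aryl TIPS and TBS ethers and the stilbene should tolerate dilute methanolic HCl, and both alkene isomers are carried on.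

Step 19
Reactants: 28 the triarylethylene diol of step 18
Product: 29 2-[(1S)-1-(RS2)-2-{4-[(TBS)oxy]phenyl}ethyl]-5-[(E)-2-{4-[(TBS)oxy]phenyl}ethenyl]benzene-1,3-diol
Conditions: TRIP (3,3'-bis(2,4,6-triisopropylphenyl)-1,1'-binaphthyl-2,2'-diyl hydrogen phosphate, 10 mol %, whichever enantiomer gives S at C3), Hantzsch ester (diethyl 2,6-dimethyl-1,4-dihydropyridine-3,5-dicarboxylate, 1.5 equiv), toluene, 30 °C
Reagents that add atoms: none
Why: Organocatalytic asymmetric transfer hydrogenation of an ortho-hydroxy 1,1-diarylalkene: the chiral phosphoric acid protonates C2 of either alkene isomer to give the ring A ortho-quinone methide bound to the phosphate, and the Hantzsch ester held by the same phosphate delivers hydride to one face of C3. C3 is set S under catalyst control; the distant centres of ring system 2 should have little influence.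

Step 20
Reactants: 29 the heptasilyl ether of step 19
Product: 30 2-[(1S)-1-[(2S,3S)-3-(3,5-dihydroxyphenyl)-2-(2,4-dihydroxyphenyl)-4-hydroxy-2,3-dihydro-1-benzofuran-6-yl]-2-(4-hydroxyphenyl)ethyl]-5-[(E)-2-(4-hydroxyphenyl)ethenyl]benzene-1,3-diol (seco-phenol)
Conditions: TBAF (10 equiv), AcOH (10 equiv), THF, 0 °C to rt; CaCO3 and sulfonic acid resin work-up; argon
Reagents that add atoms: none
Why: Fluoride cleavage of seven aryl silyl ethers; acetic acid buffering keeps the polyphenol from standing as an air-sensitive phenoxide, and nothing in the medium can ionise C2'–O1' or touch the stilbene.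

Step 21
Reactants: 30 seco-phenol
Product: 32 (2S,3S)-3-[(2S,3S)-3-(3,5-dihydroxyphenyl)-2-(2,4-dihydroxyphenyl)-4-hydroxy-2,3-dihydro-1-benzofuran-6-yl]-2-(4-hydroxyphenyl)-6-[(E)-2-(4-hydroxyphenyl)ethenyl]-2,3-dihydro-1-benzofuran-4-ol (CNP0118407.1), via para-quinone methide 31 (not isolated)
Conditions: engineered 4-alkylphenol oxidase of the vanillyl alcohol oxidase family (covalent FAD; eugenol oxidase scaffold with widened substrate tunnel), air, catalase, 50 mM potassium phosphate pH 7.5, 10 vol % DMSO, 25 °C; then pH 5, 1 h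
Reagents that add atoms: none
Why: Proposed new method: the 4-hydroxybenzyl group of 30 is its only secondary benzylic CH2 para to a phenol, so with that phenolate in the anion-binding site of the flavoenzyme the flavin N5 can take a hydride from C2 and give para-quinone methide 31, as these oxidases do with 4-ethyl- and 4-propylphenol (closest known reaction type: flavin-dependent dehydrogenation of 4-alkylphenols to para-quinone methides that are captured by water); reduced flavin is reoxidised by O2 to H2O2, which catalase removes. In 31 a ring A hydroxyl lies within reach of the electrophilic exocyclic carbon and adds in a 5-exo-trig oxa-1,6-addition that restores the phenol and forms O1–C2 and dihydrobenzofuran 1; the two flanking hydroxyls are equivalent, so there is no regiochemical choice. C2 is set by the existing C3 centre: the C2 aryl group takes the face anti to the hub on C3, and because the benzylic aryl ether can re-open to 31 the trans (2S,3S) ring is also the thermodynamic outcome. Three selectivities are needed: CH2 over the tertiary, ring-locked C2'–H of ring system 2, CH2 over the new C2–H of the product (further dehydrogenation to benzofurans), and cyclisation over loss of the C3 proton from 31 (which would give the triarylethylene). The first two rest on the substrate, since only the CH2 can place a C–H bond over the flavin while C2'–H and C2–H are tertiary and shielded by trans aryl neighbours, backed by a pocket shaped by mutagenesis and by stopping once 30 is consumed. The third rests on the proximity of the ring A phenol, and any water adduct at C2 should re-ionise to 31 and close at pH 5.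

## Compound list

1 | 4-bromo-2,6-dimethoxybenzaldehyde | COc1cc(Br)cc(OC)c1C=O | starting material
2 | 4-bromo-2,6-dihydroxybenzaldehyde | O=Cc1c(O)cc(Br)cc1O | intermediate
3 | 2,4-dihydroxybenzaldehyde | O=Cc1ccc(O)cc1O | starting material
4 | 2,4-bis(TIPS-oxy)benzaldehyde | O=Cc1ccc(O[Si](C(C)C)(C(C)C)C(C)C)cc1O[Si](C(C)C)(C(C)C)C(C)C | intermediate
5 | [2,4-bis(TIPS-oxy)phenyl]methanol | OCc1ccc(O[Si](C(C)C)(C(C)C)C(C)C)cc1O[Si](C(C)C)(C(C)C)C(C)C | intermediate
6 | 4-bromo-2-hydroxy-6-{[2,4-bis(TIPS-oxy)phenyl]methoxy}benzaldehyde | O=Cc1c(O)cc(Br)cc1OCc1ccc(O[Si](C(C)C)(C(C)C)C(C)C)cc1O[Si](C(C)C)(C(C)C)C(C)C | intermediate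
7 | 5-bromobenzene-1,3-diol | Oc1cc(O)cc(Br)c1 | starting material
8 | 1-bromo-3,5-bis(TIPS-oxy)benzene | Brc1cc(O[Si](C(C)C)(C(C)C)C(C)C)cc(O[Si](C(C)C)(C(C)C)C(C)C)c1 | intermediate
9 | [3,5-bis(TIPS-oxy)phenyl]lithium | [Li]c1cc(O[Si](C(C)C)(C(C)C)C(C)C)cc(O[Si](C(C)C)(C(C)C)C(C)C)c1 | intermediate
10 | (4-bromo-2-hydroxy-6-{[2,4-bis(TIPS-oxy)phenyl]methoxy}phenyl)[3,5-bis(TIPS-oxy)phenyl]methanol, racemic | OC(c1cc(O[Si](C(C)C)(C(C)C)C(C)C)cc(O[Si](C(C)C)(C(C)C)C(C)C)c1)c1c(O)cc(Br)cc1OCc1ccc(O[Si](C(C)C)(C(C)C)C(C)C)cc1O[Si](C(C)C)(C(C)C)C(C)C | intermediate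
11 | (4-bromo-2-hydroxy-6-{[2,4-bis(TIPS-oxy)phenyl]methoxy}phenyl)[3,5-bis(TIPS-oxy)phenyl]methanone | O=C(c1cc(O[Si](C(C)C)(C(C)C)C(C)C)cc(O[Si](C(C)C)(C(C)C)C(C)C)c1)c1c(O)cc(Br)cc1OCc1ccc(O[Si](C(C)C)(C(C)C)C(C)C)cc1O[Si](C(C)C)(C(C)C)C(C)C | intermediate
12 | hydrazone of 11 (C=N isomer mixture) | NN=C(c1cc(O[Si](C(C)C)(C(C)C)C(C)C)cc(O[Si](C(C)C)(C(C)C)C(C)C)c1)c1c(O)cc(Br)cc1OCc1ccc(O[Si](C(C)C)(C(C)C)C(C)C)cc1O[Si](C(C)C)(C(C)C)C(C)C | intermediate
13 | O-TIPS ether of hydrazone 12 | NN=C(c1cc(O[Si](C(C)C)(C(C)C)C(C)C)cc(O[Si](C(C)C)(C(C)C)C(C)C)c1)c1c(O[Si](C(C)C)(C(C)C)C(C)C)cc(Br)cc1OCc1ccc(O[Si](C(C)C)(C(C)C)C(C)C)cc1O[Si](C(C)C)(C(C)C)C(C)C | intermediate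
14 | diaryldiazomethane from 13 | [N-]=[N+]=C(c1cc(O[Si](C(C)C)(C(C)C)C(C)C)cc(O[Si](C(C)C)(C(C)C)C(C)C)c1)c1c(O[Si](C(C)C)(C(C)C)C(C)C)cc(Br)cc1OCc1ccc(O[Si](C(C)C)(C(C)C)C(C)C)cc1O[Si](C(C)C)(C(C)C)C(C)C | intermediate
15 | (2R,3S)-6-bromo-2-[2,4-bis(TIPS-oxy)phenyl]-3-[3,5-bis(TIPS-oxy)phenyl]-4-(TIPS-oxy)-2,3-dihydro-1-benzofuran (cis) | Brc1cc(O[Si](C(C)C)(C(C)C)C(C)C)c2c(c1)O[C@@H](c1ccc(O[Si](C(C)C)(C(C)C)C(C)C)cc1O[Si](C(C)C)(C(C)C)C(C)C)[C@H]2c1cc(O[Si](C(C)C)(C(C)C)C(C)C)cc(O[Si](C(C)C)(C(C)C)C(C)C)c1 | intermediate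
16 | (2S,3S)-6-bromo-2-[2,4-bis(TIPS-oxy)phenyl]-3-[3,5-bis(TIPS-oxy)phenyl]-4-(TIPS-oxy)-2,3-dihydro-1-benzofuran (trans; RS2–Br) | Brc1cc(O[Si](C(C)C)(C(C)C)C(C)C)c2c(c1)O[C@H](c1ccc(O[Si](C(C)C)(C(C)C)C(C)C)cc1O[Si](C(C)C)(C(C)C)C(C)C)[C@H]2c1cc(O[Si](C(C)C)(C(C)C)C(C)C)cc(O[Si](C(C)C)(C(C)C)C(C)C)c1 | intermediate
17 | 4-bromo-2,6-bis(methoxymethoxy)benzaldehyde | COCOc1cc(Br)cc(OCOC)c1C=O | intermediate
18 | tert-butyldimethyl(4-vinylphenoxy)silane | C=Cc1ccc(O[Si](C)(C)C(C)(C)C)cc1 | starting material
19 | 4-[(E)-2-{4-[(TBS)oxy]phenyl}ethenyl]-2,6-bis(methoxymethoxy)benzaldehyde | O=Cc1c(OCOC)cc(/C=C/c2ccc(O[Si](C)(C)C(C)(C)C)cc2)cc1OCOC | intermediate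
20 | RS2–Li, the 6-lithio derivative of 16 | [Li]c1cc(O[Si](C(C)C)(C(C)C)C(C)C)c2c(c1)O[C@H](c1ccc(O[Si](C(C)C)(C(C)C)C(C)C)cc1O[Si](C(C)C)(C(C)C)C(C)C)[C@H]2c1cc(O[Si](C(C)C)(C(C)C)C(C)C)cc(O[Si](C(C)C)(C(C)C)C(C)C)c1 | intermediate
21 | {4-[(E)-2-{4-[(TBS)oxy]phenyl}ethenyl]-2,6-bis(methoxymethoxy)phenyl}(RS2)methanol, both carbinol epimers | OC(c1c(OCOC)cc(/C=C/c2ccc(O[Si](C)(C)C(C)(C)C)cc2)cc1OCOC)c1cc(O[Si](C(C)C)(C(C)C)C(C)C)c2c(c1)O[C@H](c1ccc(O[Si](C(C)C)(C(C)C)C(C)C)cc1O[Si](C(C)C)(C(C)C)C(C)C)[C@H]2c1cc(O[Si](C(C)C)(C(C)C)C(C)C)cc(O[Si](C(C)C)(C(C)C)C(C)C)c1 | intermediate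
22 | {4-[(E)-2-{4-[(TBS)oxy]phenyl}ethenyl]-2,6-bis(methoxymethoxy)phenyl}(RS2)methanone | O=C(c1c(OCOC)cc(/C=C/c2ccc(O[Si](C)(C)C(C)(C)C)cc2)cc1OCOC)c1cc(O[Si](C(C)C)(C(C)C)C(C)C)c2c(c1)O[C@H](c1ccc(O[Si](C(C)C)(C(C)C)C(C)C)cc1O[Si](C(C)C)(C(C)C)C(C)C)[C@H]2c1cc(O[Si](C(C)C)(C(C)C)C(C)C)cc(O[Si](C(C)C)(C(C)C)C(C)C)c1 | intermediate
23 | 4-[(TBS)oxy]benzaldehyde | O=Cc1ccc(O[Si](C)(C)C(C)(C)C)cc1 | starting material
24 | {4-[(TBS)oxy]phenyl}methanol | OCc1ccc(O[Si](C)(C)C(C)(C)C)cc1 | intermediate
25 | tert-butyl[4-(chloromethyl)phenoxy]dimethylsilane | ClCc1ccc(O[Si](C)(C)C(C)(C)C)cc1 | intermediate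
26 | {4-[(TBS)oxy]benzyl}magnesium chloride | Cl[Mg]Cc1ccc(O[Si](C)(C)C(C)(C)C)cc1 | intermediate
27 | 1-{4-[(E)-2-{4-[(TBS)oxy]phenyl}ethenyl]-2,6-bis(methoxymethoxy)phenyl}-1-(RS2)-2-{4-[(TBS)oxy]phenyl}ethan-1-ol, both carbinol epimers | OC(Cc1ccc(O[Si](C)(C)C(C)(C)C)cc1)(c1c(OCOC)cc(/C=C/c2ccc(O[Si](C)(C)C(C)(C)C)cc2)cc1OCOC)c1cc(O[Si](C(C)C)(C(C)C)C(C)C)c2c(c1)O[C@H](c1ccc(O[Si](C(C)C)(C(C)C)C(C)C)cc1O[Si](C(C)C)(C(C)C)C(C)C)[C@H]2c1cc(O[Si](C(C)C)(C(C)C)C(C)C)cc(O[Si](C(C)C)(C(C)C)C(C)C)c1 | intermediate
28 | 2-{1-(RS2)-2-{4-[(TBS)oxy]phenyl}ethenyl}-5-[(E)-2-{4-[(TBS)oxy]phenyl}ethenyl]benzene-1,3-diol, E/Z mixture at the triaryl alkene (left unspecified in the SMILES) | Oc1cc(/C=C/c2ccc(O[Si](C)(C)C(C)(C)C)cc2)cc(O)c1C(=Cc1ccc(O[Si](C)(C)C(C)(C)C)cc1)c1cc(O[Si](C(C)C)(C(C)C)C(C)C)c2c(c1)O[C@H](c1ccc(O[Si](C(C)C)(C(C)C)C(C)C)cc1O[Si](C(C)C)(C(C)C)C(C)C)[C@H]2c1cc(O[Si](C(C)C)(C(C)C)C(C)C)cc(O[Si](C(C)C)(C(C)C)C(C)C)c1 | intermediate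
29 | 2-[(1S)-1-(RS2)-2-{4-[(TBS)oxy]phenyl}ethyl]-5-[(E)-2-{4-[(TBS)oxy]phenyl}ethenyl]benzene-1,3-diol | CC(C)(C)[Si](C)(C)Oc1ccc(/C=C/c2cc(O)c(c(O)c2)[C@@H](Cc2ccc(O[Si](C)(C)C(C)(C)C)cc2)c2cc(O[Si](C(C)C)(C(C)C)C(C)C)c3c(c2)O[C@H](c2ccc(O[Si](C(C)C)(C(C)C)C(C)C)cc2O[Si](C(C)C)(C(C)C)C(C)C)[C@H]3c2cc(O[Si](C(C)C)(C(C)C)C(C)C)cc(O[Si](C(C)C)(C(C)C)C(C)C)c2)cc1 | intermediate
30 | seco-phenol, 2-[(1S)-1-[(2S,3S)-3-(3,5-dihydroxyphenyl)-2-(2,4-dihydroxyphenyl)-4-hydroxy-2,3-dihydro-1-benzofuran-6-yl]-2-(4-hydroxyphenyl)ethyl]-5-[(E)-2-(4-hydroxyphenyl)ethenyl]benzene-1,3-diol | Oc1ccc(/C=C/c2cc(O)c(c(O)c2)[C@@H](Cc2ccc(O)cc2)c2cc(O)c3c(c2)O[C@H](c2ccc(O)cc2O)[C@H]3c2cc(O)cc(O)c2)cc1 | intermediate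
31 | para-quinone methide, 4-{(2S)-2-[(2S,3S)-3-(3,5-dihydroxyphenyl)-2-(2,4-dihydroxyphenyl)-4-hydroxy-2,3-dihydro-1-benzofuran-6-yl]-2-{2,6-dihydroxy-4-[(E)-2-(4-hydroxyphenyl)ethenyl]phenyl}ethylidene}cyclohexa-2,5-dien-1-one | Oc1ccc(/C=C/c2cc(O)c(c(O)c2)[C@@H](C=C2C=CC(=O)C=C2)c2cc(O)c3c(c2)O[C@H](c2ccc(O)cc2O)[C@H]3c2cc(O)cc(O)c2)cc1 | intermediate
32 | (2S,3S)-3-[(2S,3S)-3-(3,5-dihydroxyphenyl)-2-(2,4-dihydroxyphenyl)-4-hydroxy-2,3-dihydro-1-benzofuran-6-yl]-2-(4-hydroxyphenyl)-6-[(E)-2-(4-hydroxyphenyl)ethenyl]-2,3-dihydro-1-benzofuran-4-ol | Oc1ccc(/C=C/c2cc(O)c3c(c2)O[C@H](c2ccc(O)cc2)[C@H]3c2cc(O)c3c(c2)O[C@H](c2ccc(O)cc2O)[C@H]3c2cc(O)cc(O)c2)cc1 | target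

## Step count and least certain steps

Total: 21 steps. Longest linear sequence: 15 steps (3 → 4 → 5 → 6 → 10 → 11 → 12 → 13 → 16 → 21 → 22 → 27 → 28 → 29 → 30 → 32; steps 2, 3, 4, 6–10, 13, 14, 17–21).

**Step 21 (key step).**
- Most likely failures: no turnover because 30 is far larger than the natural substrates of the enzyme family; loss of the C3 proton from 31 (the alkene-forming branch of these oxidases), which erases C3; further dehydrogenation of the product at C2–H or of ring system 2 at C2'–H to benzofurans.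
- Fallback (known chemistry), from 28 to 32: TFA in CH2Cl2 at 0 °C effects acid-catalysed hydroalkoxylation of the ortho-hydroxy stilbene. Reversible protonation at C3 gives the C2 benzylic cation, which a ring A hydroxyl captures to close ring 1 trans. C3 is then not controlled, so the heptasilyl ether of the target F1 forms together with its (2R,3R) isomer F2. The two are diastereomers and are separated by preparative HPLC. F1 is desilylated with TBAF/AcOH to 32.

**Step 10.**
- Most likely failure: erosion of enantioselectivity or of clean insertion (azine formation, carbene dimerisation), because the carbene carbon is flanked by two ortho oxygen substituents and may not sit in the chiral pocket as simpler substrates do.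
- Fallback, from 13 to 16: MnO2, then achiral Rh2(OAc)4, then TFA give the trans ring as a racemate, that is 16 with its enantiomer F3. Preparative chiral-phase SFC returns enantiopure 16 (resolution in place of asymmetric induction).

**Step 19.**
- Most likely failure: poor facial selectivity in hydride delivery to a fully substituted quinone-methide carbon whose two substituents (hub aryl, benzyl) differ little in size, with background acid-catalysed ring closure as a side channel.
- Fallback, from 28 to 29: reduction with the Hantzsch ester and achiral diphenyl phosphate gives 29 together with its C3 epimer F4. Because ring system 2 is already enantiopure these are diastereomers, and they are separated by preparative HPLC.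

**Step 18.**
- Most likely failure: loss of the two TBS ethers, or premature closure of ring 1, during acid cleavage of the MOM groups on a substrate that ionises easily.
- Fallback, from 22 to 29: the MOM ethers are removed at the ketone stage, where cleavage is assisted by the ortho carbonyl (dilute HCl in MeOH, 0 °C), to give dihydroxy ketone F5. Excess 26 adds to it to give carbinol triol F6. TRIP of the required handedness and the Hantzsch ester then dehydrate and reduce F6 directly to 29, with no alkene isolated and no strong acid.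

**Step 17.**
- Most likely failure: attack through the ortho ring position of the benzyl Grignard reagent (a known pathway with crowded carbonyl partners), Wurtz coupling while 26 is formed, or no addition to the doubly ortho-substituted ketone.
- Fallback, from 19 and 26 to 27: addition of 26 to aldehyde 19 gives secondary carbinol F7, and Dess–Martin oxidation gives deoxybenzoin F8. Aryllithium 20 is transmetallated with anhydrous CeCl3 to the arylcerium dichloride F9 (trivalent cerium), which adds to the enolisable ketone F8 without deprotonating it and gives 27.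

## Further compounds

F1 | step 21 | heptasilyl ether of 32 (2S,3S,2'S,3'S; ring A 4-OH free) | CC(C)(C)[Si](C)(C)Oc1ccc(/C=C/c2cc(O)c3c(c2)O[C@H](c2ccc(O[Si](C)(C)C(C)(C)C)cc2)[C@H]3c2cc(O[Si](C(C)C)(C(C)C)C(C)C)c3c(c2)O[C@H](c2ccc(O[Si](C(C)C)(C(C)C)C(C)C)cc2O[Si](C(C)C)(C(C)C)C(C)C)[C@H]3c2cc(O[Si](C(C)C)(C(C)C)C(C)C)cc(O[Si](C(C)C)(C(C)C)C(C)C)c2)cc1
F2 | step 21 | (2R,3R,2'S,3'S) diastereomer of F1 | CC(C)(C)[Si](C)(C)Oc1ccc(/C=C/c2cc(O)c3c(c2)O[C@@H](c2ccc(O[Si](C)(C)C(C)(C)C)cc2)[C@@H]3c2cc(O[Si](C(C)C)(C(C)C)C(C)C)c3c(c2)O[C@H](c2ccc(O[Si](C(C)C)(C(C)C)C(C)C)cc2O[Si](C(C)C)(C(C)C)C(C)C)[C@H]3c2cc(O[Si](C(C)C)(C(C)C)C(C)C)cc(O[Si](C(C)C)(C(C)C)C(C)C)c2)cc1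
F3 | step 10 | (2R,3R) enantiomer of 16 | Brc1cc(O[Si](C(C)C)(C(C)C)C(C)C)c2c(c1)O[C@@H](c1ccc(O[Si](C(C)C)(C(C)C)C(C)C)cc1O[Si](C(C)C)(C(C)C)C(C)C)[C@@H]2c1cc(O[Si](C(C)C)(C(C)C)C(C)C)cc(O[Si](C(C)C)(C(C)C)C(C)C)c1
F4 | step 19 | (1R) epimer of 29 at C3 | CC(C)(C)[Si](C)(C)Oc1ccc(/C=C/c2cc(O)c(c(O)c2)[C@H](Cc2ccc(O[Si](C)(C)C(C)(C)C)cc2)c2cc(O[Si](C(C)C)(C(C)C)C(C)C)c3c(c2)O[C@H](c2ccc(O[Si](C(C)C)(C(C)C)C(C)C)cc2O[Si](C(C)C)(C(C)C)C(C)C)[C@H]3c2cc(O[Si](C(C)C)(C(C)C)C(C)C)cc(O[Si](C(C)C)(C(C)C)C(C)C)c2)cc1
F5 | step 18 | {4-[(E)-2-{4-[(TBS)oxy]phenyl}ethenyl]-2,6-dihydroxyphenyl}(RS2)methanone | O=C(c1c(O)cc(/C=C/c2ccc(O[Si](C)(C)C(C)(C)C)cc2)cc1O)c1cc(O[Si](C(C)C)(C(C)C)C(C)C)c2c(c1)O[C@H](c1ccc(O[Si](C(C)C)(C(C)C)C(C)C)cc1O[Si](C(C)C)(C(C)C)C(C)C)[C@H]2c1cc(O[Si](C(C)C)(C(C)C)C(C)C)cc(O[Si](C(C)C)(C(C)C)C(C)C)c1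
F6 | step 18 | 2-[1-hydroxy-1-(RS2)-2-{4-[(TBS)oxy]phenyl}ethyl]-5-[(E)-2-{4-[(TBS)oxy]phenyl}ethenyl]benzene-1,3-diol, both carbinol epimers | OC(Cc1ccc(O[Si](C)(C)C(C)(C)C)cc1)(c1c(O)cc(/C=C/c2ccc(O[Si](C)(C)C(C)(C)C)cc2)cc1O)c1cc(O[Si](C(C)C)(C(C)C)C(C)C)c2c(c1)O[C@H](c1ccc(O[Si](C(C)C)(C(C)C)C(C)C)cc1O[Si](C(C)C)(C(C)C)C(C)C)[C@H]2c1cc(O[Si](C(C)C)(C(C)C)C(C)C)cc(O[Si](C(C)C)(C(C)C)C(C)C)c1
F7 | step 17 | 1-{4-[(E)-2-{4-[(TBS)oxy]phenyl}ethenyl]-2,6-bis(methoxymethoxy)phenyl}-2-{4-[(TBS)oxy]phenyl}ethan-1-ol, racemic | OC(Cc1ccc(O[Si](C)(C)C(C)(C)C)cc1)c1c(OCOC)cc(/C=C/c2ccc(O[Si](C)(C)C(C)(C)C)cc2)cc1OCOC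
F8 | step 17 | 1-{4-[(E)-2-{4-[(TBS)oxy]phenyl}ethenyl]-2,6-bis(methoxymethoxy)phenyl}-2-{4-[(TBS)oxy]phenyl}ethan-1-one | O=C(Cc1ccc(O[Si](C)(C)C(C)(C)C)cc1)c1c(OCOC)cc(/C=C/c2ccc(O[Si](C)(C)C(C)(C)C)cc2)cc1OCOC
F9 | step 17 | RS2–CeCl2, arylcerium dichloride from 20 | Cl[Ce](Cl)c1cc(O[Si](C(C)C)(C(C)C)C(C)C)c2c(c1)O[C@H](c1ccc(O[Si](C(C)C)(C(C)C)C(C)C)cc1O[Si](C(C)C)(C(C)C)C(C)C)[C@H]2c1cc(O[Si](C(C)C)(C(C)C)C(C)C)cc(O[Si](C(C)C)(C(C)C)C(C)C)c1
A1 | alternative 1 | resorcinol mono-TIPS ether with the 1-(3,5-dimethoxyphenyl)-2-[(TBS)oxy]-2-(4-methoxyphenyl)ethyl chain between its oxygens and an (E)-4-methoxystyryl group para to it | COc1ccc(/C=C/c2cc(O)c(c(O[Si](C(C)C)(C(C)C)C(C)C)c2)[C@H](c2cc(OC)cc(OC)c2)[C@H](O[Si](C)(C)C(C)(C)C)c2ccc(OC)cc2)cc1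
A2 | alternative 1 | 3-[(E)-2-(4-methoxyphenyl)ethenyl]cyclobut-2-en-1-one | COc1ccc(/C=C/C2=CC(=O)C2)cc1
A3 | alternative 1 | triisopropylsilyl ynol ether carrying the 1-(3,5-dimethoxyphenyl)-2-[(TBS)oxy]-2-(4-methoxyphenyl)ethyl chain on the alkyne | CC(C)[Si](OC#C[C@H](c1cc(OC)cc(OC)c1)[C@H](O[Si](C)(C)C(C)(C)C)c1ccc(OC)cc1)(C(C)C)C(C)C
A4 | alternative 2 | (2S,3S)-6-bromo-2-(2,4-dimethoxyphenyl)-3-(3,5-dimethoxyphenyl)-4-methoxy-2,3-dihydro-1-benzofuran | Brc1cc(OC)c2c(c1)O[C@H](c1ccc(OC)cc1OC)[C@H]2c1cc(OC)cc(OC)c1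
A5 | alternative 2 | 5-bromo-2-[(3,5-dimethoxyphenyl)(4-methylbenzenesulfonyl)methyl]-3-methoxyphenol, racemic | Cc1ccc(cc1)S(=O)(=O)C(c1cc(OC)cc(OC)c1)c1c(O)cc(Br)cc1OC
A6 | alternative 2 | 1-[(2,4-dimethoxyphenyl)methyl]-trans-2,5-dimethylthiolan-1-ium trifluoromethanesulfonate, one enantiomer (the structure does not show its hand) | CC1CCC(C)[S+]1Cc1ccc(OC)cc1OC.[O-]S(=O)(=O)C(F)(F)F
A7 | alternative 3 | methyl (2S,3S)-6-(benzyloxy)-4-methoxy-2-(4-methoxyphenyl)-2,3-dihydro-1-benzofuran-3-carboxylate (trans) | c1ccccc1COc2cc(OC)c3c(c2)O[C@H](c2ccc(OC)cc2)[C@H]3C(=O)OC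
A8 | alternative 3 | (2S)-7-(benzyloxy)-5-methoxy-2-(4-methoxyphenyl)-2,3-dihydro-4H-chromen-4-one | COc1ccc(cc1)[C@@H]1CC(=O)c2c(OC)cc(OCc3ccccc3)cc2O1
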